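**Plan**
Cuts, in retrosynthetic order: the O7–acyl bond of a ring C enol lactone (frees the acid); the C6–CH2 bond of the prenyl group (back to an O5 allyl ether, [3,3]); the C8–CH(Pr)/O7–acyl pair (annulation with hex-2-enal); the C6–CH2(cyclobutyl) bond (reductive alkylation with aldehyde 19); the O1–C2 bond of ring B, which contracts the pyranone to a benzofuran-3(2H)-one.
Forward order: ring B by reductive ring expansion, then C6 alkylation, ring C lactone, O5 ether, dearomatising Claisen rearrangement, cross-metathesis, lactone opening; the cyclobutane is made separately by [2+2] photocycloaddition and enters as 19.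
Enabling feature: in ring B the array O1–C2(Me)2–C3H2–C4(=O) is a cyclised acetone aldol with O1 β to the ketone. Its isomer with O1 on the α-carbon is a 2-(2-hydroxypropan-2-yl)benzofuran-3(2H)-one. Two-electron reduction cleaves that α C–O bond, and O1 recloses on the carbinol carbon.
Stereochemistry: cyclobutane centres from (R)-γ-valerolactone (face-selective [2+2], then epimerisation to trans); CH(Pr) from a chiral carbene catalyst; quaternary C6 by 1,3-chirality transfer from (S)-but-3-en-2-ol.

Key step: step 2

Remark: locants follow chroman-4-one numbering (O1, C2, C3, C4, C4a, C5–C8, C8a); ring A is the carbocycle, ring B the pyranone, ring C the lactone.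
Remark: the enolised triketone of the target is one compound in all tautomeric forms and is drawn as given (5-hydroxy-7-oxo).
Remark: 4,6-dimethoxybenzofuran-3(2H)-one is taken as commercially available.

Step 1
Reactants: 1 4,6-dimethoxybenzofuran-3(2H)-one; 2 acetone
Product: 3 2-(2-hydroxypropan-2-yl)-4,6-dimethoxybenzofuran-3(2H)-one (racemic)
Conditions: LiN(i-Pr)2, THF, −78 °C; acetone; AcOH quench at −78 °C
Reagents that add atoms: acetone, CC(C)=O
Why: Directed aldol addition of the lithium enolate to acetone places the future C2(Me)2 carbon on the carbon α to the ketone; the new stereocentre is racemic and is erased in step 2.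

Step 2
Reactants: 3 2-(2-hydroxypropan-2-yl)-4,6-dimethoxybenzofuran-3(2H)-one
Product: 6 5,7-dimethoxy-2,2-dimethylchroman-4-one, via ring-opened ketol 4 (not isolated), via enone 5 (not isolated)
Conditions: Zn dust, AcOH, 25 °C; filter; p-TsOH·H2O (cat.), 80 °C
Reagents that add atoms: none
Why: Zinc transfers two electrons to the aryl ketone of 3 and the ketyl expels the α-aryloxy oxygen O1, so the furanone opens to a zinc enolate that acetic acid protonates to ketol 4; acid then dehydrates the tertiary carbinol to enone 5. The closest known reaction types are the Zn/AcOH cleavage of phenacyl aryl ethers and the acid-mediated cyclisation of 2'-hydroxyaryl enones to chroman-4-ones. Ring B closes by 6-endo-trig oxa-Michael addition of the freed O1–H to the β,β-dimethyl terminus, so all five atoms of the furanone ring are kept and the former exocyclic carbinol carbon is inserted between O1 and the old C2 (five to six ring atoms). No stereocentre is formed, and that of racemic 3 is lost. The step needs α C–O scission without reduction of enone 5, which removal of the zinc before heating should secure, and regioselective reclosure, which is secured because O1–H is the only hydroxyl flanking the ketone (the other ortho position carries OMe).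

Step 3
Reactants: 6 5,7-dimethoxy-2,2-dimethylchroman-4-one
Product: 7 5,7-dihydroxy-2,2-dimethylchroman-4-one
Conditions: BBr3, CH2Cl2, −78 → 25 °C; then H2O
Reagents that add atoms: none
Why: Lewis-acid cleavage of both aryl methyl ethers frees the phenols; any transient opening of ring B recloses to the same compound because the opened triol is symmetric.

Step 4
Reactants: 8 (R)-γ-valerolactone
Product: 10 (5R)-5-methylfuran-2(5H)-one, via selenide 9 (not isolated)
Conditions: LiN(i-Pr)2, THF, −78 °C; PhSeBr; then H2O2, CH2Cl2, 0 → 25 °C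
Reagents that add atoms: none
Why: α-Selenenylation of the lactone enolate and syn-elimination of the selenoxide give the butenolide; the chiral-pool C5 centre is untouched, and base is avoided afterwards because the γ-hydrogen is acidic.

Step 5
Reactants: 10 (5R)-5-methylfuran-2(5H)-one; 11 2-methylpropene
Product: 12 (1R,4R,5R)-4,6,6-trimethyl-3-oxabicyclo[3.2.0]heptan-2-one
Conditions: hν (medium-pressure Hg lamp, Pyrex), 2-methylpropene (excess), acetone, −40 °C
Reagents that add atoms: 2-methylpropene, CC(C)=C
Why: Enone–alkene [2+2] photocycloaddition: head-to-tail orientation puts CMe2 on the β-carbon, the fusion is cis, and the alkene adds anti to the C5 methyl group, which sets both ring-fusion centres; minor isomers are diastereomers and are separated here.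

Step 6
Reactants: 12 (1R,4R,5R)-4,6,6-trimethyl-3-oxabicyclo[3.2.0]heptan-2-one; 13 N,O-dimethylhydroxylamine hydrochloride
Product: 14 (1R,2R)-2-[(1R)-1-hydroxyethyl]-N-methoxy-N,3,3-trimethylcyclobutane-1-carboxamide (cis)
Conditions: MeNHOMe·HCl, i-PrMgCl, THF, −20 → 0 °C
Reagents that add atoms: N,O-dimethylhydroxylamine hydrochloride, CNOC.Cl
Why: Aminolysis of the γ-lactone by the magnesium amide gives the Weinreb amide and frees the secondary alcohol without touching a stereocentre.

Step 7
Reactants: 14 (1R,2R)-2-[(1R)-1-hydroxyethyl]-N-methoxy-N,3,3-trimethylcyclobutane-1-carboxamide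
Product: 16 (1R,2S)-2-acetyl-N-methoxy-N,3,3-trimethylcyclobutane-1-carboxamide (trans), via cis ketone 15 (not isolated)
Conditions: Dess–Martin periodinane, NaHCO3, CH2Cl2, 0 → 25 °C; Na2S2O3 wash; then DBU (0.2 equiv), CH2Cl2, 25 °C
Reagents that add atoms: none
Why: Dess–Martin oxidation gives the cis methyl ketone, and enolisation of the ketone (far more acidic than the amide α-position) epimerises only the acetyl-bearing carbon to the more stable trans-1,2-disubstituted cyclobutane.

Step 8
Reactants: 16 (1R,2S)-2-acetyl-N-methoxy-N,3,3-trimethylcyclobutane-1-carboxamide; 17 methyltriphenylphosphonium bromide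
Product: 18 (1R,2R)-N-methoxy-N,3,3-trimethyl-2-(prop-1-en-2-yl)cyclobutane-1-carboxamide (trans)
Conditions: Ph3PCH3Br, KOt-Bu, THF, 0 → 25 °C
Reagents that add atoms: methyltriphenylphosphonium bromide, C[P+](c1ccccc1)(c1ccccc1)c1ccccc1.[Br-]
Why: Wittig methylenation turns the methyl ketone into the isopropenyl group; the Weinreb amide is inert to the ylide and no stereocentre changes.

Step 9
Reactants: 18 (1R,2R)-N-methoxy-N,3,3-trimethyl-2-(prop-1-en-2-yl)cyclobutane-1-carboxamide
Product: 19 (1R,2R)-3,3-dimethyl-2-(prop-1-en-2-yl)cyclobutane-1-carbaldehyde (trans)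
Conditions: i-Bu2AlH, THF, −78 °C; Rochelle salt work-up
Reagents that add atoms: none
Why: Partial reduction of the Weinreb amide stops at the aldehyde through the chelated tetrahedral intermediate; the α-centre is already in the thermodynamically preferred trans arrangement.

Step 10
Reactants: 7 5,7-dihydroxy-2,2-dimethylchroman-4-one; 19 (1R,2R)-3,3-dimethyl-2-(prop-1-en-2-yl)cyclobutane-1-carbaldehyde
Product: 21 6-{[(1S,2R)-3,3-dimethyl-2-(prop-1-en-2-yl)cyclobutyl]methyl}-5,7-dihydroxy-2,2-dimethylchroman-4-one, via ortho-quinone methide 20 (not isolated)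
Conditions: L-proline (20 mol %), Hantzsch ester, CH2Cl2/EtOH, 25 °C
Reagents that add atoms: none
Why: Organocatalytic reductive alkylation: amine-catalysed Knoevenagel-type condensation at C6, the carbon flanked by the two free hydroxyls, gives the ortho-quinone methide, which the Hantzsch ester reduces by hydride transfer; no stereocentre is formed.

Step 11
Reactants: 21 6-{[(1S,2R)-3,3-dimethyl-2-(prop-1-en-2-yl)cyclobutyl]methyl}-5,7-dihydroxy-2,2-dimethylchroman-4-one; 22 (E)-hex-2-enal
Product: 23 ring C lactone: 21 annulated across O7 and C8 by a (4R)-4-propyl-3,4-dihydropyran-2-one ring (5-OH free)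
Conditions: chiral aminoindanol-derived N-mesityl triazolium chloride (10 mol %, the enantiomer that gives 4R), DBU (20 mol %), 3,3',5,5'-tetra-tert-butyldiphenoquinone, toluene, 25 °C
Reagents that add atoms: (E)-hex-2-enal, CCC/C=C/C=O
Why: Oxidative N-heterocyclic-carbene catalysis turns the enal into an α,β-unsaturated acyl azolium; C8, the only free ring position, adds to its β-carbon and the adjacent O7 lactonises (the annulation known for naphthols and 1,3-diones), and the chiral azolium shields one face so that the CH(propyl) centre should form as R.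

Step 12
Reactants: 23 ring C lactone; 24 (S)-but-3-en-2-ol
Product: 25 5-O-[(R)-but-3-en-2-yl] ether of 23
Conditions: PPh3, DIAD, THF, 0 → 25 °C
Reagents that add atoms: (S)-but-3-en-2-ol, C=C[C@H](C)O
Why: Mitsunobu etherification of the only remaining hydroxyl proceeds by SN2 displacement with inversion, so the (S)-alcohol gives the (R)-configured branched allyl aryl ether.

Step 13
Reactants: 25 5-O-[(R)-but-3-en-2-yl] ether of 23
Product: 26 dearomatised 5-oxo compound carrying (E)-but-2-enyl and the cyclobutylmethyl group on quaternary C6 (6R in this intermediate; same spatial arrangement as the target)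
Conditions: toluene, 110 °C, sealed tube
Reagents that add atoms: none
Why: Aromatic Claisen rearrangement ([3,3]) from O5 can reach only C6 because C4a carries the acyl carbon; the chair transition state with the methyl group equatorial should transfer the (R) configuration of the ether carbon to C6 and give the (E)-butenyl group, and the product cannot rearomatise.

Step 14
Reactants: 26 dearomatised (E)-but-2-enyl compound; 27 2-methylbut-2-ene
Product: 28 6-prenyl ring C lactone (6S in this intermediate; same spatial arrangement as the target)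
Conditions: second-generation Grubbs catalyst RuCl2(=CHPh)(H2IMes)(PCy3) (5 mol %), 2-methylbut-2-ene/CH2Cl2, 40 °C
Reagents that add atoms: 2-methylbut-2-ene, CC=C(C)C
Why: Olefin cross-metathesis exchanges the ethylidene terminus for isopropylidene (but-2-enyl to prenyl); the hindered isopropenyl group and the tetrasubstituted ring alkenes should not take part and no stereocentre is touched.

Step 15
Reactants: 28 6-prenyl ring C lactone
Product: 29 target acid CNP0358381.1
Conditions: LiOH, THF/H2O, 0 °C; then 1 M HCl
Reagents that add atoms: lithium hydroxide, [Li+].[OH-]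
Why: Saponification of the enol lactone, an activated ester, releases the carboxylic acid and the C7 enolate, which settles as the hydrogen-bonded 5-hydroxy-7-oxo tautomer on acidification; no stereocentre is affected.

**Compound list**
1 | 4,6-dimethoxybenzofuran-3(2H)-one | COc1cc2OCC(=O)c2c(OC)c1 | starting material
2 | acetone | CC(C)=O | starting material
3 | 2-(2-hydroxypropan-2-yl)-4,6-dimethoxybenzofuran-3(2H)-one (racemic) | COc1cc2OC(C(C)(C)O)C(=O)c2c(OC)c1 | intermediate
4 | 3-hydroxy-1-(2-hydroxy-4,6-dimethoxyphenyl)-3-methylbutan-1-one | COc1cc(O)c(C(=O)CC(C)(C)O)c(OC)c1 | intermediate (not isolated)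
5 | 1-(2-hydroxy-4,6-dimethoxyphenyl)-3-methylbut-2-en-1-one | COc1cc(O)c(C(=O)C=C(C)C)c(OC)c1 | intermediate (not isolated)
6 | 5,7-dimethoxy-2,2-dimethylchroman-4-one | COc1cc2OC(C)(C)CC(=O)c2c(OC)c1 | intermediate
7 | 5,7-dihydroxy-2,2-dimethylchroman-4-one | CC1(C)CC(=O)c2c(O)cc(O)cc2O1 | intermediate
8 | (R)-γ-valerolactone, (5R)-5-methyloxolan-2-one | C[C@@H]1CCC(=O)O1 | starting material
9 | (5R)-5-methyl-3-(phenylselanyl)oxolan-2-one (mixture at C3) | C[C@@H]1CC([Se]c2ccccc2)C(=O)O1 | intermediate (not isolated)
10 | (5R)-5-methylfuran-2(5H)-one | C[C@@H]1C=CC(=O)O1 | intermediate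
11 | 2-methylpropene | CC(C)=C | starting material
12 | (1R,4R,5R)-4,6,6-trimethyl-3-oxabicyclo[3.2.0]heptan-2-one (cis-fused, cyclobutane anti to the 4-methyl) | O=C1O[C@H](C)[C@@H]2[C@H]1CC2(C)C | intermediate
13 | N,O-dimethylhydroxylamine hydrochloride | CNOC.Cl | starting material
14 | (1R,2R)-2-[(1R)-1-hydroxyethyl]-N-methoxy-N,3,3-trimethylcyclobutane-1-carboxamide (cis) | C[C@@H](O)[C@@H]1[C@H](C(=O)N(C)OC)CC1(C)C | intermediate
15 | (1R,2R)-2-acetyl-N-methoxy-N,3,3-trimethylcyclobutane-1-carboxamide (cis) | CC(=O)[C@@H]1[C@H](C(=O)N(C)OC)CC1(C)C | intermediate (not isolated)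
16 | (1R,2S)-2-acetyl-N-methoxy-N,3,3-trimethylcyclobutane-1-carboxamide (trans) | CC(=O)[C@H]1[C@H](C(=O)N(C)OC)CC1(C)C | intermediate
17 | methyltriphenylphosphonium bromide | C[P+](c1ccccc1)(c1ccccc1)c1ccccc1.[Br-] | starting material
18 | (1R,2R)-N-methoxy-N,3,3-trimethyl-2-(prop-1-en-2-yl)cyclobutane-1-carboxamide (trans) | C=C(C)[C@H]1[C@H](C(=O)N(C)OC)CC1(C)C | intermediate
19 | (1R,2R)-3,3-dimethyl-2-(prop-1-en-2-yl)cyclobutane-1-carbaldehyde (trans) | C=C(C)[C@H]1[C@H](C=O)CC1(C)C | intermediate
20 | ortho-quinone methide from 7 and 19 (6-alkylidene-5-hydroxy-2,2-dimethyl-2,3-dihydro-4H-chromene-4,7(6H)-dione) | C=C(C)[C@H]1[C@H](C=C2C(=O)C=C3OC(C)(C)CC(=O)C3=C2O)CC1(C)C | intermediate (not isolated)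
21 | 6-{[(1S,2R)-3,3-dimethyl-2-(prop-1-en-2-yl)cyclobutyl]methyl}-5,7-dihydroxy-2,2-dimethylchroman-4-one | C=C(C)[C@H]1[C@H](Cc2c(O)cc3OC(C)(C)CC(=O)c3c2O)CC1(C)C | intermediate
22 | (E)-hex-2-enal | CCC/C=C/C=O | starting material
23 | ring C lactone: 21 annulated across O7 and C8 by a (4R)-4-propyl-3,4-dihydropyran-2-one ring, 5-OH free | C=C(C)[C@H]1[C@H](Cc2c3OC(=O)C[C@@H](CCC)c3c3OC(C)(C)CC(=O)c3c2O)CC1(C)C | intermediate
24 | (S)-but-3-en-2-ol | C=C[C@H](C)O | starting material
25 | 5-O-[(R)-but-3-en-2-yl] ether of 23 | C=C(C)[C@H]1[C@H](Cc2c3OC(=O)C[C@@H](CCC)c3c3OC(C)(C)CC(=O)c3c2O[C@H](C)C=C)CC1(C)C | intermediate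
26 | dearomatised 5-oxo ring C lactone with (E)-but-2-enyl and the cyclobutylmethyl group on quaternary C6 (6R) | C=C(C)[C@H]1[C@H](C[C@@]2(C/C=C/C)C(=O)C3=C(OC(C)(C)CC3=O)C4=C2OC(=O)C[C@H]4CCC)CC1(C)C | intermediate
27 | 2-methylbut-2-ene | CC=C(C)C | starting material
28 | 6-prenyl ring C lactone (6S) | C=C(C)[C@H]1[C@H](C[C@@]2(CC=C(C)C)C(=O)C3=C(OC(C)(C)CC3=O)C4=C2OC(=O)C[C@H]4CCC)CC1(C)C | intermediate
29 | CNP0358381.1, (R)-3-substituted hexanoic acid of the 6,6-dialkyl-5-hydroxy-2,2-dimethylchromane-4,7-dione | C=C(C)[C@H]1[C@H](C[C@]2(CC=C(C)C)C(=O)C([C@H](CCC)CC(=O)O)=C3OC(C)(C)CC(=O)C3=C2O)CC1(C)C | target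

**Totals**
Total steps: 15. Longest linear sequence: 12 steps (steps 4–9, then 10–15, from (R)-γ-valerolactone).

**Steps most likely to fail**

Step 10. The condensation may attack C8 as well as C6 (poor regioselectivity between the two free ring positions), and the ortho-quinone methide may dimerise or tautomerise to a vinylphenol before hydride transfer. The fallback sets out from 7 and 19 and returns to the route at 21. Compound 7 is silylated at the non-chelated hydroxyl (TBSCl, imidazole) to 7-[(tert-butyldimethylsilyl)oxy]-5-hydroxy-2,2-dimethylchroman-4-one F1. This is iodinated ortho to the free hydroxyl (BnMe3N·ICl2, CaCO3) to 7-[(tert-butyldimethylsilyl)oxy]-5-hydroxy-6-iodo-2,2-dimethylchroman-4-one F2. Aldehyde 19 is reduced (NaBH4) to [(1R,2R)-3,3-dimethyl-2-(prop-1-en-2-yl)cyclobutyl]methanol F3, converted (I2, PPh3, imidazole) into (1R,2R)-1-(iodomethyl)-3,3-dimethyl-2-(prop-1-en-2-yl)cyclobutane F4, and then (Zn dust, LiCl) into {[(1R,2R)-3,3-dimethyl-2-(prop-1-en-2-yl)cyclobutyl]methyl}zinc iodide F5. Negishi coupling of F2 with F5 (Pd(OAc)2, a dialkylbiarylphosphine, THF) gives the 7-O-(tert-butyldimethylsilyl) ether of 21 F6, and Bu4NF removes the silyl group to give 21.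

Step 12. The hydrogen-bonded, doubly ortho-substituted phenol may react sluggishly, and displacement may leak to the SN2' pathway, giving the linear butenyl ether that would later deliver a reversed 1-methylallyl group. The fallback sets out from 23 and returns at 25. It is an asymmetric allylic etherification with (E)-but-2-enyl methyl carbonate under zerovalent palladium (Pd2(dba)3·CHCl3 with a chiral trans-1,2-diaminocyclohexane-derived bis(2-diphenylphosphinobenzamide) ligand, the enantiomer that gives the (R)-branched ether). The ligand-controlled π-allyl complex should favour attack of the phenoxide at the substituted terminus. It makes no new compound.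

Step 13. Chirality transfer may be incomplete (boat or axial-methyl transition states, seen as (Z)-alkene), and the butenyl group may drift by a further [3,3] shift to C8 or return to the ether. The fallback sets out from 23 and returns at 28, bypassing 25 and 26. It is a Tsuji–Trost dearomative C6-prenylation of the phenol with tert-butyl (3-methylbut-2-en-1-yl) carbonate (Pd2(dba)3·CHCl3, the same class of chiral bisphosphine, zerovalent palladium), in which the catalyst controls the face of C6. Any C6 epimer is a diastereomer and would be separated. It makes no new compound.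

Further compounds
F1 | step 10 | 7-[(tert-butyldimethylsilyl)oxy]-5-hydroxy-2,2-dimethylchroman-4-one | CC1(C)CC(=O)c2c(O)cc(O[Si](C)(C)C(C)(C)C)cc2O1
F2 | step 10 | 7-[(tert-butyldimethylsilyl)oxy]-5-hydroxy-6-iodo-2,2-dimethylchroman-4-one | CC1(C)CC(=O)c2c(O)c(I)c(O[Si](C)(C)C(C)(C)C)cc2O1
F3 | step 10 | [(1R,2R)-3,3-dimethyl-2-(prop-1-en-2-yl)cyclobutyl]methanol | C=C(C)[C@H]1[C@H](CO)CC1(C)C
F4 | step 10 | (1R,2R)-1-(iodomethyl)-3,3-dimethyl-2-(prop-1-en-2-yl)cyclobutane | C=C(C)[C@H]1[C@H](CI)CC1(C)C
F5 | step 10 | {[(1R,2R)-3,3-dimethyl-2-(prop-1-en-2-yl)cyclobutyl]methyl}zinc iodide | C=C(C)[C@H]1[C@H](C[Zn]I)CC1(C)C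
F6 | step 10 | 7-O-(tert-butyldimethylsilyl) ether of 21 | C=C(C)[C@H]1[C@H](Cc2c(O[Si](C)(C)C(C)(C)C)cc3OC(C)(C)CC(=O)c3c2O)CC1(C)C
F0 | step 12 | none | none
F0 | step 13 | none | none
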